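**Retrosynthetic overview**
- Rings A and B are bought: ring B as 2,5-dimethoxyphenol 1, O-prenylated with prenyl bromide 2 to arene 3; ring A as phloroacetophenone 4, masked as its tetrakis-TMS enol ether 5.
- Key disconnection C3–C1′ (the CH2–aryl bond of the deoxybenzoin): the ketone α-carbon is made an electrophile as the iodine(III) enolonium 6 and is attacked by the C–H of 3 para to the prenyloxy group (→ 7 → deoxybenzoin 8).
- Last disconnection at C2: one-carbon insertion with DMF-DMA 9 (via enaminone 10) closes the pyranone ring C, giving brandisianin A 11.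
- Order of ring formation: A and B preformed, C last (the only ring made).

Assumptions: the target has no stereocentre and is achiral, so no stereocontrol is needed. 2,5-Dimethoxyphenol is taken as a catalogue compound. BF3·OEt2 in step 3 is a Lewis-acid activator that the reaction itself does not consume.

**Step 1**
Reactants: 1 2,5-dimethoxyphenol; 2 prenyl bromide (1-bromo-3-methylbut-2-ene)
Product: 3 1,4-dimethoxy-2-[(3-methylbut-2-en-1-yl)oxy]benzene
Conditions: K2CO3 (1.5 equiv), acetone, reflux, 6 h
Reagents that add atoms: prenyl bromide (compound 2), CC(C)=CCBr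
Why: Williamson ether synthesis, in which the phenoxide displaces the primary allylic bromide by SN2 at oxygen (K2CO3/acetone favours O- over C-alkylation) and no stereocentre is formed.

**Step 2**
Reactants: 4 2′,4′,6′-trihydroxyacetophenone (dried from the commercial monohydrate by toluene azeotrope)
Product: 5 trimethyl({1-[2,4,6-tris(trimethylsilyloxy)phenyl]ethenyl}oxy)silane
Conditions: TMSOTf (4.4 equiv), Et3N (6 equiv), CH2Cl2, 0 °C → rt; evaporate, take up in pentane, filter under Ar (no aqueous work-up), use crude
Reagents that add atoms: trimethylsilyl triflate, C[Si](C)(C)OS(=O)(=O)C(F)(F)F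
Why: Soft enolisation/O-silylation with TMSOTf/Et3N silylates the three phenols and converts the methyl ketone into its only possible TMS enol ether, giving a substrate with no free OH for the oxidant of step 3.

**Step 3**
Reactants: 5 trimethyl({1-[2,4,6-tris(trimethylsilyloxy)phenyl]ethenyl}oxy)silane; 3 1,4-dimethoxy-2-[(3-methylbut-2-en-1-yl)oxy]benzene
Product: 8 2-[2,5-dimethoxy-4-(3-methylbut-2-enyloxy)phenyl]-1-(2,4,6-trihydroxyphenyl)ethan-1-one, via iodine(III) enolonium 6 (not isolated), via tris-TMS deoxybenzoin 7 (not isolated)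
Conditions: PhI(OH)OTs (Koser's reagent, 1.0 equiv), BF3·OEt2 (1.5 equiv), CH2Cl2, −78 °C, add 5 (1.1 equiv), 10 min; then 3 (2.0 equiv, excess recovered), −78 → −30 °C; quench MeOH/sat. aq NaHCO3 at −30 °C, then 10% aq citric acid/MeOH, rt, 30 min
Reagents that add atoms: none
Why: Proposed new method: Koser's reagent activated by BF3·OEt2 is known to turn TMS enol ethers at −78 °C into O-bound iodine(III) enolates (enolonium species) whose former enolate α-carbon is electrophilic and is C-arylated by indoles, pyrroles and similar π-nucleophiles; here enolonium 6 is intercepted in a Friedel–Crafts-type SN2′ attack (loss of PhI) by trialkoxyarene 3 at its most nucleophilic position (para to the prenyloxy and ortho to a methoxy group, the usual SEAr site of 1,2,4-trialkoxybenzenes), which sets the 2′,5′-dimethoxy-4′-prenyloxy pattern without pre-functionalising the arene, while the enol ether (far more nucleophilic than the hindered silyloxy ring or the prenyl alkene) consumes the limiting I(III) before 3 is added, the phenols stay masked as TMS ethers until the mild acidic work-up, and no stereocentre is formed.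

**Step 4**
Reactants: 8 2-[2,5-dimethoxy-4-(3-methylbut-2-enyloxy)phenyl]-1-(2,4,6-trihydroxyphenyl)ethan-1-one; 9 N,N-dimethylformamide dimethyl acetal (DMF-DMA)
Product: 11 brandisianin A (5,7-dihydroxy-3-[2,5-dimethoxy-4-(3-methylbut-2-enyloxy)phenyl]-4H-chromen-4-one), via enaminone 10 (not isolated)
Conditions: DMF-DMA (2.5 equiv), THF, 60 °C, 3 h; then AcOH (5 equiv), rt, 30 min
Reagents that add atoms: DMF-DMA (compound 9), COC(OC)N(C)C
Why: Amide-acetal isoflavone annulation, in which the doubly activated CH2 is aminomethylenated to enaminone 10 and an ortho-phenol closes the pyranone by oxa-Michael addition–elimination of Me2NH (the symmetrical A ring gives one regioisomer, the second ortho-OH remains as the hydrogen-bonded 5-OH, the neutral conditions spare the prenyl ether, and no stereocentre is formed).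

**Compound list**
1 | 2,5-dimethoxyphenol | COc1ccc(OC)c(O)c1 | starting material
2 | prenyl bromide (1-bromo-3-methylbut-2-ene) | CC(C)=CCBr | starting material
3 | 1,4-dimethoxy-2-[(3-methylbut-2-en-1-yl)oxy]benzene | COc1ccc(OC)c(OCC=C(C)C)c1 | intermediate
4 | 2′,4′,6′-trihydroxyacetophenone (phloroacetophenone) | CC(=O)c1c(O)cc(O)cc1O | starting material
5 | trimethyl({1-[2,4,6-tris(trimethylsilyloxy)phenyl]ethenyl}oxy)silane | C=C(O[Si](C)(C)C)c1c(O[Si](C)(C)C)cc(O[Si](C)(C)C)cc1O[Si](C)(C)C | intermediate
6 | iodine(III) enolonium: phenyl(tosyloxy)-λ3-iodanyl enolate of the tris-TMS ketone (O-bound) | C=C(OI(c1ccccc1)OS(=O)(=O)c1ccc(C)cc1)c1c(O[Si](C)(C)C)cc(O[Si](C)(C)C)cc1O[Si](C)(C)C | intermediate (not isolated)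
7 | 2-[2,5-dimethoxy-4-(3-methylbut-2-enyloxy)phenyl]-1-[2,4,6-tris(trimethylsilyloxy)phenyl]ethan-1-one | COc1cc(CC(=O)c2c(O[Si](C)(C)C)cc(O[Si](C)(C)C)cc2O[Si](C)(C)C)c(OC)cc1OCC=C(C)C | intermediate (not isolated)
8 | 2-[2,5-dimethoxy-4-(3-methylbut-2-enyloxy)phenyl]-1-(2,4,6-trihydroxyphenyl)ethan-1-one | COc1cc(CC(=O)c2c(O)cc(O)cc2O)c(OC)cc1OCC=C(C)C | intermediate
9 | N,N-dimethylformamide dimethyl acetal | COC(OC)N(C)C | starting material
10 | 3-(dimethylamino)-2-[2,5-dimethoxy-4-(3-methylbut-2-enyloxy)phenyl]-1-(2,4,6-trihydroxyphenyl)prop-2-en-1-one (E/Z not controlled, irrelevant) | COc1cc(C(=CN(C)C)C(=O)c2c(O)cc(O)cc2O)c(OC)cc1OCC=C(C)C | intermediate (not isolated)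
11 | brandisianin A | COc1cc(-c2coc3cc(O)cc(O)c3c2=O)c(OC)cc1OCC=C(C)C | target

**Totals**
Total step count: 4. Longest linear sequence: 3 steps (4 → 5 → 8 → 11, or 1 → 3 → 8 → 11).

**Three steps most likely to fail**

Step 3 (highest risk). The iodine(III) species could attack the silyloxy-rich A ring, oxidise arene 3 by electron transfer, or add to the prenyl alkene. The fallback puts the iodine(III) on the arene instead of on the enolate, so the aryl carbon carries the reversed polarity. It sets out from 3: treatment with [hydroxy(tosyloxy)iodo]mesitylene in MeCN at rt (SEAr at the same C–H) gives [2,5-dimethoxy-4-(3-methylbut-2-enyloxy)phenyl](mesityl)iodonium tosylate F1. Cu(OTf)2 (10 mol %) with 2,6-di-tert-butylpyridine in CH2Cl2 at rt then transfers the less hindered aryl group of this salt to the enol-ether carbon of 5 (Cu(I)/Cu(III) arylation). This gives 7, and the same citric acid work-up brings the sequence back to the route at 8.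

Step 4. DMF-DMA can methylate the acidic 4-OH of the A ring (the future 7-OH) or leave the ring closure incomplete. The fallback replaces the amide acetal by a base-mediated Claisen C-formylation. It sets out from 8: NaH (5 equiv) and ethyl formate in THF, 0 °C → rt, give 2,5,7-trihydroxy-3-[2,5-dimethoxy-4-(3-methylbut-2-enyloxy)phenyl]chroman-4-one F2, the cyclic hemiacetal of the β-keto aldehyde. Dehydration in AcOH at 50 °C comes back to the route at 11.

Step 2. Persilylation may be incomplete, or 5 may be too moisture-labile to handle. The fallback changes to ester masking, which also deactivates the A ring, at the cost of two extra steps. It sets out from 4: Ac2O/pyridine/DMAP gives 2,4,6-triacetoxyacetophenone F3. TMSOTf/Et3N then gives the isolable 1-(2,4,6-triacetoxyphenyl)ethenyl trimethylsilyl ether F4. The enolonium arylation with 3 under the step 3 conditions gives 2-[2,5-dimethoxy-4-(3-methylbut-2-enyloxy)phenyl]-1-(2,4,6-triacetoxyphenyl)ethan-1-one F5. K2CO3/MeOH at 0 °C removes the acetates and comes back to the route at 8.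

**Further compounds**
F1 | step 3 | [2,5-dimethoxy-4-(3-methylbut-2-enyloxy)phenyl](mesityl)iodonium tosylate | COc1cc([I+]c2c(C)cc(C)cc2C)c(OC)cc1OCC=C(C)C.Cc1ccc(cc1)S(=O)(=O)[O-]
F2 | step 4 | 2,5,7-trihydroxy-3-[2,5-dimethoxy-4-(3-methylbut-2-enyloxy)phenyl]chroman-4-one (mixture of racemic diastereomers, both centres erased on dehydration) | OC1Oc2cc(O)cc(O)c2C(=O)C1c1cc(OC)c(OCC=C(C)C)cc1OC
F3 | step 2 | 2,4,6-triacetoxyacetophenone | CC(=O)c1c(OC(C)=O)cc(OC(C)=O)cc1OC(C)=O
F4 | step 2 | 1-(2,4,6-triacetoxyphenyl)ethenyl trimethylsilyl ether | C=C(O[Si](C)(C)C)c1c(OC(C)=O)cc(OC(C)=O)cc1OC(C)=O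
F5 | step 2 | 2-[2,5-dimethoxy-4-(3-methylbut-2-enyloxy)phenyl]-1-(2,4,6-triacetoxyphenyl)ethan-1-one | COc1cc(CC(=O)c2c(OC(C)=O)cc(OC(C)=O)cc2OC(C)=O)c(OC)cc1OCC=C(C)C
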